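**Retrosynthetic overview**

1. Building blocks: eugenol (1), taken via borane 2 to dihydroconiferyl alcohol (3) and via iodane 4 to spirodienone 5, plus 4-propylsyringol (6); dienone 7 leads to target 8.
2. Key disconnection: the diaryl ether C–O bond of 8, between the phenolic oxygen of 6 and the ring carbon ortho to the free OH of the guaiacyl unit, giving 6 + the dearomatised, electrophilic guaiacyl unit 5.
3. 5 comes from 3 by oxidative dearomatisation (C–O spiroetherification); 3 comes from 1 by anti-Markovnikov hydration of the allyl group.
4. Rings: both benzene rings are bought. The only ring made is the spiro-tetrahydrofuran of 5 (step 2), opened again when the guaiacyl ring rearomatises in step 3.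

Assumption: the target has no stereocentre or stereogenic axis (it is achiral), so the structure as drawn is the single compound to be made; 5 and 7 are racemic and lose their stereocentre on rearomatisation.

**Route**

Step 1
Reactants: 1 eugenol (4-allyl-2-methoxyphenol)
Product: 3 dihydroconiferyl alcohol [4-(3-hydroxypropyl)-2-methoxyphenol], via B-alkyl-9-BBN aryl borinate 2 (not isolated)
Conditions: 9-BBN (2.2 equiv), THF, 0 °C → rt; then 3 M NaOH, 30% H2O2, 0 °C → rt
Reagents that add atoms: hydrogen peroxide, OO
Why: Brown hydroboration–oxidation: one equivalent of 9-BBN caps the phenol as its borinate (H2 evolved), the second adds boron to the terminal allyl carbon (anti-Markovnikov), and alkaline peroxide turns C–B into C–OH and hydrolyses the O–B bond; no stereocentre is formed.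

Step 2
Reactants: 3 dihydroconiferyl alcohol
Product: 5 (±)-7-methoxy-1-oxaspiro[4.5]deca-6,9-dien-8-one, via aryloxy(acetoxy)phenyl-λ3-iodane 4 (not isolated)
Conditions: PhI(OAc)2 (1.1 equiv), (CF3)2CHOH, 0 °C, 15 min; NaHCO3 work-up
Reagents that add atoms: none
Why: Hypervalent-iodine oxidative dearomatisation (dearomatising spiroetherification): ligand exchange gives 4, loss of PhI and acetate makes the para carbon electrophilic, and the tethered primary alcohol closes the five-membered ring (5-exo) faster than any external nucleophile in non-nucleophilic HFIP; the spiro carbon is a stereocentre formed as a racemate, which is irrelevant because it becomes an aromatic carbon again in step 3.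

Step 3
Reactants: 5 (±)-7-methoxy-1-oxaspiro[4.5]deca-6,9-dien-8-one; 6 4-propylsyringol (2,6-dimethoxy-4-propylphenol)
Product: 8 2-(2,6-dimethoxy-4-propylphenoxy)-4-(3-hydroxypropyl)-6-methoxyphenol (target), via 6-aryloxycyclohexa-2,4-dienone 7 (not isolated)
Conditions: 5 added over 2 h to 6 (2.5 equiv), (PhO)2P(O)OH (10 mol%), CH2Cl2/(CF3)2CHOH 4:1, −20 → 0 °C
Reagents that add atoms: none
Why: Proposed new method: Brønsted-acid-catalysed ring-opening SN2′ aryloxylation of a spiro p-quinol ether – the phosphoric acid protonates/H-bonds the spiro-ether oxygen of 5 (the leaving group) while its P=O end carries the OH of 6, whose ortho and para carbons are all substituted so it can bond only through oxygen; O-attack at C-9 (the only unsubstituted carbon α to the carbonyl) with shift of the C9=C10 double bond to C10=C5 opens the tetrahydrofuran, frees the 3-hydroxypropyl chain and gives 7, which enolises irreversibly to 8 (the transient stereocentre of 7 is lost); attack at the substituted carbon C-7 gives only a mixed ketal that re-ionises under the acid, and an electron-transfer variant (oxidised guaiacyl unit + 6 → two phenoxyl radicals) would collapse to the same O–C bond; the closest known reaction type is the acid/HFIP-promoted SN2′ substitution of quinone monoacetals by arene carbon nucleophiles α to the carbonyl (C–C bond formation), not yet shown with a spiro mono-ether whose tethered alkoxide is the leaving group or for diaryl ether C–O formation with a 2,4,6-trisubstituted phenol.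

**Compound list**

1 | eugenol (4-allyl-2-methoxyphenol) | C=CCc1ccc(O)c(OC)c1 | starting material
2 | 9-{3-[4-(9-borabicyclo[3.3.1]nonan-9-yloxy)-3-methoxyphenyl]propyl}-9-borabicyclo[3.3.1]nonane | COc1cc(CCCB2C3CCCC2CCC3)ccc1OB1C2CCCC1CCC2 | intermediate (not isolated)
3 | dihydroconiferyl alcohol, 4-(3-hydroxypropyl)-2-methoxyphenol | COc1cc(CCCO)ccc1O | intermediate
4 | [4-(3-hydroxypropyl)-2-methoxyphenoxy](acetoxy)(phenyl)-λ3-iodane | COc1cc(CCCO)ccc1OI(OC(C)=O)c1ccccc1 | intermediate (not isolated)
5 | (±)-7-methoxy-1-oxaspiro[4.5]deca-6,9-dien-8-one (racemic at the spiro carbon) | COC1=CC2(CCCO2)C=CC1=O | intermediate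
6 | 4-propylsyringol (2,6-dimethoxy-4-propylphenol) | CCCc1cc(OC)c(O)c(OC)c1 | starting material
7 | (±)-6-(2,6-dimethoxy-4-propylphenoxy)-4-(3-hydroxypropyl)-2-methoxycyclohexa-2,4-dien-1-one (racemic, transient) | COC1=CC(CCCO)=CC(Oc2c(OC)cc(CCC)cc2OC)C1=O | intermediate (not isolated)
8 | 2-(2,6-dimethoxy-4-propylphenoxy)-4-(3-hydroxypropyl)-6-methoxyphenol (achiral) | CCCc1cc(OC)c(Oc2cc(CCCO)cc(OC)c2O)c(OC)c1 | target

**Step count and risks**

Total steps: 3. Longest linear sequence: 3 (1 → 3 → 5 → 8); 6 is bought and enters in step 3.

Steps most likely to fail, most risky first: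

Step 3 (the proposed new coupling). The risks are:
- oxa-Michael addition of 6 at C-10 followed by elimination, which gives the meta-aryloxy isomer;
- acid-induced dienone–phenol rearrangement of 5 to a chromanol;
- benzylic proton loss to a quinone methide;
- hydride or electron transfer from the easily oxidised 6;
- a second arylation of 8 by 5.

The fallback uses known chemistry only, sets out from 3 and comes back to the route at 8. Iodinate 3 ortho to the phenol (I2, KI, aq. NaHCO3) to 4-(3-hydroxypropyl)-2-iodo-6-methoxyphenol F1. Benzylate both hydroxyls (NaH, BnBr, DMF) to 2-(benzyloxy)-5-[3-(benzyloxy)propyl]-1-iodo-3-methoxybenzene F2. Couple F2 with 6 in an Ullmann diaryl ether synthesis (CuI, picolinic acid, K3PO4, DMSO, 90 °C) to 2-(benzyloxy)-5-[3-(benzyloxy)propyl]-1-(2,6-dimethoxy-4-propylphenoxy)-3-methoxybenzene F3. Hydrogenolyse both benzyl ethers (H2, Pd/C, EtOAc) to 8.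

Step 2. The risks are capture of the oxidised phenol at the methoxy-bearing ortho carbon by acetate (o-quinone ketal-type products and their Diels–Alder dimers), over-oxidation, and rearrangement of 5 on acidic silica. The fallback sets out from 1 and comes back at 8. Oxidise eugenol in methanol (PhI(OAc)2, MeOH, 0 °C) to the masked o-benzoquinone 4-allyl-6,6-dimethoxycyclohexa-2,4-dien-1-one F4, used at once because it dimerises on standing. Treat it with 6 under the step-3 acid conditions: loss of methanol and O-attack at the free carbon α to the carbonyl give 4-allyl-2-(2,6-dimethoxy-4-propylphenoxy)-6-methoxyphenol F5. Hydroboration–oxidation as in step 1 (9-BBN; NaOH, H2O2) then gives 8. This fallback keeps the new C–O coupling but changes the electrophile to a ketal with an external leaving group and moves the hydroboration to the end; if the coupling itself fails, the step-3 fallback applies.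

Step 1. The risks are incomplete hydroboration because the free phenol consumes borane, and oxidative darkening of the electron-rich phenolate in alkaline peroxide. The fallback sets out from 1 and comes back at 3. Acetylate the phenol (Ac2O, pyridine) to 4-allyl-2-methoxyphenyl acetate F6, hydroborate with 1.1 equiv 9-BBN in THF, and let the NaOH/H2O2 work-up oxidise the borane and saponify the aryl acetate in the same flask to give 3.

**Further compounds**

F1 | step 3 | 4-(3-hydroxypropyl)-2-iodo-6-methoxyphenol | COc1cc(CCCO)cc(I)c1O
F2 | step 3 | 2-(benzyloxy)-5-[3-(benzyloxy)propyl]-1-iodo-3-methoxybenzene | COc1cc(CCCOCc2ccccc2)cc(I)c1OCc1ccccc1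
F3 | step 3 | 2-(benzyloxy)-5-[3-(benzyloxy)propyl]-1-(2,6-dimethoxy-4-propylphenoxy)-3-methoxybenzene | CCCc1cc(OC)c(Oc2cc(CCCOCc3ccccc3)cc(OC)c2OCc2ccccc2)c(OC)c1
F4 | step 2 | 4-allyl-6,6-dimethoxycyclohexa-2,4-dien-1-one | COC1(OC)C=C(CC=C)C=CC1=O
F5 | step 2 | 4-allyl-2-(2,6-dimethoxy-4-propylphenoxy)-6-methoxyphenol | CCCc1cc(OC)c(Oc2cc(CC=C)cc(OC)c2O)c(OC)c1
F6 | step 1 | 4-allyl-2-methoxyphenyl acetate (eugenyl acetate) | COc1cc(CC=C)ccc1OC(C)=O
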